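Retrosynthesis: remove the sixteen O-benzyl groups; cut the lower-unit gallate at its C3–O acyl bond; cut C4–C4a of the lower unit (ring C); cut O1–C2 of the lower unit (aryl ether); cut the interflavan bond upper C4–lower C8; cut the upper gallate. This leaves (−)-epigallocatechin, 3,5-bis(benzyloxy)phenol, tri-O-benzylgallic acid and an epoxy alcohol made from 3,4,5-tris(benzyloxy)benzaldehyde.
Forward: the upper unit keeps its natural rings A, B and C; its C4 cation arylates the phenol (the future ring A of the lower unit) next to the OH; the phenol oxygen is etherified with the epoxy alcohol; ring C of the lower unit is closed last, on the dimeric ether; galloylation and hydrogenolysis finish the route.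
Enabling feature: ring A of the lower unit is a phloroglucinol tri-ether, so C4a is ortho to O1 and to the C5 oxygen and para to the C7 oxygen. Once C8 carries the upper unit, C4a is the only free carbon ortho to O1, and the O1–C2–C3–C4 chain holds the terminal epoxide carbon C4 at six-ring distance. The epoxide oxygen is the activating group and stays as the C3 hydroxyl that is then galloylated.
Stereochemistry: upper C2 and C3 come from natural epigallocatechin; upper C4 (β) comes from attack on the C4 cation anti to the C3 acyloxy group; lower C3 comes from Sharpless epoxidation with L-(+)-DIPT; lower C2 comes from Mitsunobu inversion; the ring closure touches neither.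

Key step: step 8

Remark: the target is read as (−)-epigallocatechin 3-O-gallate-(4β→8)-(−)-epigallocatechin 3-O-gallate, upper unit (2R,3R,4R), lower unit (2R,3R); flavan numbering (O1, C2, C3, C4, C4a, C5 to C8, C8a) is used for both units.

Step 1
Reactants: 1 (−)-epigallocatechin
Product: 2 5,7,3′,4′,5′-penta-O-benzyl-(−)-epigallocatechin, (2R,3R)-5,7-bis(benzyloxy)-2-[3,4,5-tris(benzyloxy)phenyl]chroman-3-ol
Conditions: BnBr (5.5 equiv), K2CO3, DMF, argon, 0 °C to rt
Reagents that add atoms: benzyl bromide, BrCc1ccccc1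
Why: Williamson ether synthesis in which carbonate deprotonates only the five phenols, so the secondary C3 hydroxyl stays free, while exclusion of air and low temperature protect the pyrogallol ring from oxidation and C2 from epimerization.

Step 2
Reactants: 2 penta-O-benzyl-(−)-epigallocatechin
Product: 3 (2R,3R,4S)-5,7-bis(benzyloxy)-4-(2-ethoxyethoxy)-2-[3,4,5-tris(benzyloxy)phenyl]chroman-3-ol (4β-ether, trans to the 3-OH)
Conditions: DDQ (2 equiv), 2-ethoxyethanol (excess), CH2Cl2, rt
Reagents that add atoms: 2-ethoxyethanol, CCOCCO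
Why: DDQ benzylic oxidation by hydride abstraction at C4, the CH2 activated by the ring A oxygens, gives a cation that the alcohol traps anti to the axial C3 hydroxyl, a known reaction type of benzylated flavan-3-ols; this C4 centre is ionized again in step 4.

Step 3
Reactants: 3 the 4β-(2-ethoxyethoxy) alcohol; 4 3,4,5-tris(benzyloxy)benzoic acid
Product: 5 (2R,3R,4S)-5,7-bis(benzyloxy)-4-(2-ethoxyethoxy)-2-[3,4,5-tris(benzyloxy)phenyl]chroman-3-yl 3,4,5-tris(benzyloxy)benzoate
Conditions: DCC, DMAP (cat), CH2Cl2, rt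
Reagents that add atoms: none
Why: Steglich esterification of the hindered secondary alcohol, which masks the only free hydroxyl of the upper unit before the Mitsunobu step and supplies the neighbouring group for step 4.

Step 4
Reactants: 5 the C4-activated upper unit; 6 3,5-bis(benzyloxy)phenol
Product: 7 (2R,3R,4S)-5,7-bis(benzyloxy)-4-[2,4-bis(benzyloxy)-6-hydroxyphenyl]-2-[3,4,5-tris(benzyloxy)phenyl]chroman-3-yl 3,4,5-tris(benzyloxy)benzoate (4β-aryl, trans to the C3 ester)
Conditions: 6 (4 equiv), BF3·OEt2 (0.3 equiv), 4 Å MS, CH2Cl2, −78 to −30 °C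
Reagents that add atoms: none
Why: Lewis-acid ionization of the C4 ether gives the benzylic C4 cation for a Friedel–Crafts arylation that is expected to come anti to the C3 acyloxy group (shielding and acyloxonium participation, giving the 4β bond) and at a phenol carbon flanked by OH and one benzyloxy group, not at the carbon between the two benzyloxy groups, the same preference that sends benzylated flavan-3-ols to C8 and not to C6.

Step 5
Reactants: 8 3,4,5-tris(benzyloxy)benzaldehyde
Product: 9 racemic 1-[3,4,5-tris(benzyloxy)phenyl]prop-2-en-1-ol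
Conditions: CH2=CHMgBr, THF, 0 °C; then H2O
Reagents that add atoms: vinylmagnesium bromide, C=C[Mg]Br
Why: Grignard 1,2-addition to the aldehyde gives the allylic alcohol, which is resolved in step 6.

Step 6
Reactants: 9 racemic 1-[3,4,5-tris(benzyloxy)phenyl]prop-2-en-1-ol
Product: 10 (S)-[(R)-oxiran-2-yl][3,4,5-tris(benzyloxy)phenyl]methanol (erythro epoxy alcohol)
Conditions: Ti(OiPr)4 (15 mol %), L-(+)-DIPT (20 mol %), t-BuOOH (0.5 equiv), 4 Å MS, CH2Cl2, −20 °C
Reagents that add atoms: tert-butyl hydroperoxide, CC(C)(C)OO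
Why: Sharpless asymmetric epoxidation run as a kinetic resolution, in which L-(+)-DIPT epoxidizes the (R)-enantiomer of 9 fast and erythro-selectively and so sets the (R)-oxirane carbon under reagent control, while the slow (S)-enantiomer of 9 stays behind and is removed by chromatography.

Step 7
Reactants: 7 the 4β-aryl phenol; 10 the erythro epoxy alcohol
Product: 11 the ether of 7 in which the phenol oxygen carries the (R)-[(R)-oxiran-2-yl][3,4,5-tris(benzyloxy)phenyl]methyl group (upper unit unchanged, 4β-aryl, 3,4-trans)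
Conditions: PPh3, DIAD, THF, 0 °C to rt
Reagents that add atoms: none
Why: Mitsunobu etherification of the phenol, the only acidic OH present, with the secondary benzylic alcohol runs by SN2 displacement with inversion and turns the (S)-carbinol of 10 into the (R)-ether carbon (future C2, cis to the C3 oxygen), the adjacent epoxide disfavouring ionization.

Step 8
Reactants: 11 the dimeric aryl ether epoxide
Product: 12 trideca-O-benzyl (−)-epigallocatechin 3-O-gallate-(4β→8)-(−)-epigallocatechin, upper unit (2R,3R,4R) with its tri-O-benzylgallate, lower unit (2R,3R) with free 3-OH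
Conditions: AuCl3 (5 mol %), AgOTf (15 mol %), 4 Å MS, CH2Cl2 (0.01 M), 0 °C to rt
Reagents that add atoms: none
Why: The silver-activated trivalent gold Lewis acid coordinates the epoxide oxygen of 11, and ring A of the lower unit attacks the terminal epoxide carbon C4 through C4a in an SN2-like intramolecular Friedel–Crafts alkylation, after which the arenium ion loses the C4a proton and proton transfer frees the C3 hydroxyl. The closest known reaction type is the gold- or Lewis-acid-catalysed cycloalkylation of aryl 2,3-epoxypropyl ethers to chroman-3-ols. Ring C closes in the 6-endo-tet mode (both epoxide carbons end up in the ring) and not by 5-exo attack at C3, because C4 is primary and unhindered whereas C3 is secondary, flanked by the aryl-bearing C2 and poorly placed for backside attack across the planar aryl–O tether. No stereocentre is created: C4 becomes a CH2 group, the C3–O bond is not broken and C2 is not touched, so the (2R,3R) cis relationship set in steps 6 and 7 is carried over unchanged. The site selectivity is secured by the substrate, since C4a is the only unsubstituted carbon ortho to O1 (C8 bears the upper unit, C6 is out of reach) and is activated by O1 and the C5 oxygen (ortho) and the C7 oxygen (para), which also fixes the 4→8 connectivity of the dimer. High dilution and low temperature are chosen to suppress intermolecular alkylation of the upper ring A and acid cleavage of the interflavan and C2–O1 bonds, the β-oxygen at C3 disfavouring ionization at C2.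

Step 9
Reactants: 12 the dimer with free lower 3-OH; 4 3,4,5-tris(benzyloxy)benzoic acid
Product: 13 hexadeca-O-benzyl rhodisin, upper unit (2R,3R,4R), lower unit (2R,3R)
Conditions: DCC, DMAP, CH2Cl2, rt
Reagents that add atoms: none
Why: Steglich esterification of the single free hydroxyl (axial C3–OH of the lower unit) installs the second protected gallate.

Step 10
Reactants: 13 hexadeca-O-benzyl rhodisin
Product: 14 rhodisin
Conditions: H2 (1 atm), Pd(OH)2/C, THF/MeOH/H2O, rt
Reagents that add atoms: none
Why: hydrogenolysis of all sixteen benzyl ethers under neutral conditions should leave the two gallate esters, the interflavan bond and the five stereocentres untouched.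

Compound list
1 | (−)-epigallocatechin | O[C@@H]1Cc2c(O)cc(O)cc2O[C@@H]1c1cc(O)c(O)c(O)c1 | starting material
2 | 5,7,3′,4′,5′-penta-O-benzyl-(−)-epigallocatechin | O[C@@H]1Cc2c(OCc3ccccc3)cc(OCc3ccccc3)cc2O[C@@H]1c1cc(OCc2ccccc2)c(OCc2ccccc2)c(OCc2ccccc2)c1 | intermediate
3 | (2R,3R,4S)-5,7-bis(benzyloxy)-4-(2-ethoxyethoxy)-2-[3,4,5-tris(benzyloxy)phenyl]chroman-3-ol | O[C@@H]1[C@@H](OCCOCC)c2c(OCc3ccccc3)cc(OCc3ccccc3)cc2O[C@@H]1c1cc(OCc2ccccc2)c(OCc2ccccc2)c(OCc2ccccc2)c1 | intermediate
4 | 3,4,5-tris(benzyloxy)benzoic acid | OC(=O)c1cc(OCc2ccccc2)c(OCc2ccccc2)c(OCc2ccccc2)c1 | starting material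
5 | (2R,3R,4S)-5,7-bis(benzyloxy)-4-(2-ethoxyethoxy)-2-[3,4,5-tris(benzyloxy)phenyl]chroman-3-yl 3,4,5-tris(benzyloxy)benzoate | O=C(O[C@@H]1[C@@H](OCCOCC)c2c(OCc3ccccc3)cc(OCc3ccccc3)cc2O[C@@H]1c1cc(OCc2ccccc2)c(OCc2ccccc2)c(OCc2ccccc2)c1)c1cc(OCc2ccccc2)c(OCc2ccccc2)c(OCc2ccccc2)c1 | intermediate
6 | 3,5-bis(benzyloxy)phenol | Oc1cc(OCc2ccccc2)cc(OCc2ccccc2)c1 | starting material
7 | (2R,3R,4S)-5,7-bis(benzyloxy)-4-[2,4-bis(benzyloxy)-6-hydroxyphenyl]-2-[3,4,5-tris(benzyloxy)phenyl]chroman-3-yl 3,4,5-tris(benzyloxy)benzoate (4β-aryl) | O=C(O[C@@H]1[C@@H](c2c(OCc3ccccc3)cc(OCc3ccccc3)cc2O)c2c(OCc3ccccc3)cc(OCc3ccccc3)cc2O[C@@H]1c1cc(OCc2ccccc2)c(OCc2ccccc2)c(OCc2ccccc2)c1)c1cc(OCc2ccccc2)c(OCc2ccccc2)c(OCc2ccccc2)c1 | intermediate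
8 | 3,4,5-tris(benzyloxy)benzaldehyde | O=Cc1cc(OCc2ccccc2)c(OCc2ccccc2)c(OCc2ccccc2)c1 | starting material
9 | racemic 1-[3,4,5-tris(benzyloxy)phenyl]prop-2-en-1-ol | OC(C=C)c1cc(OCc2ccccc2)c(OCc2ccccc2)c(OCc2ccccc2)c1 | intermediate
10 | (S)-[(R)-oxiran-2-yl][3,4,5-tris(benzyloxy)phenyl]methanol | O[C@@H](c1cc(OCc2ccccc2)c(OCc2ccccc2)c(OCc2ccccc2)c1)[C@H]1CO1 | intermediate
11 | ether of 7 with the (R)-[(R)-oxiran-2-yl][3,4,5-tris(benzyloxy)phenyl]methyl group on the phenol oxygen | O=C(O[C@@H]1[C@@H](c2c(OCc3ccccc3)cc(OCc3ccccc3)cc2O[C@H](c2cc(OCc3ccccc3)c(OCc3ccccc3)c(OCc3ccccc3)c2)[C@H]2CO2)c2c(OCc3ccccc3)cc(OCc3ccccc3)cc2O[C@@H]1c1cc(OCc2ccccc2)c(OCc2ccccc2)c(OCc2ccccc2)c1)c1cc(OCc2ccccc2)c(OCc2ccccc2)c(OCc2ccccc2)c1 | intermediate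
12 | trideca-O-benzyl (−)-epigallocatechin 3-O-gallate-(4β→8)-(−)-epigallocatechin (free 3-OH in the lower unit) | O=C(O[C@@H]1[C@@H](c2c(OCc3ccccc3)cc(OCc3ccccc3)c3c2O[C@H](c2cc(OCc4ccccc4)c(OCc4ccccc4)c(OCc4ccccc4)c2)[C@H](O)C3)c2c(OCc3ccccc3)cc(OCc3ccccc3)cc2O[C@@H]1c1cc(OCc2ccccc2)c(OCc2ccccc2)c(OCc2ccccc2)c1)c1cc(OCc2ccccc2)c(OCc2ccccc2)c(OCc2ccccc2)c1 | intermediate
13 | hexadeca-O-benzyl rhodisin | O=C(O[C@@H]1[C@@H](c2c(OCc3ccccc3)cc(OCc3ccccc3)c3c2O[C@H](c2cc(OCc4ccccc4)c(OCc4ccccc4)c(OCc4ccccc4)c2)[C@H](OC(=O)c2cc(OCc4ccccc4)c(OCc4ccccc4)c(OCc4ccccc4)c2)C3)c2c(OCc3ccccc3)cc(OCc3ccccc3)cc2O[C@@H]1c1cc(OCc2ccccc2)c(OCc2ccccc2)c(OCc2ccccc2)c1)c1cc(OCc2ccccc2)c(OCc2ccccc2)c(OCc2ccccc2)c1 | intermediate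
14 | rhodisin | O=C(O[C@@H]1[C@@H](c2c(O)cc(O)c3c2O[C@H](c2cc(O)c(O)c(O)c2)[C@H](OC(=O)c2cc(O)c(O)c(O)c2)C3)c2c(O)cc(O)cc2O[C@@H]1c1cc(O)c(O)c(O)c1)c1cc(O)c(O)c(O)c1 | target

Total step count: 10. Longest linear sequence: 8 steps (steps 1, 2, 3, 4, 7, 8, 9, 10).

Steps most likely to fail

Step 4. The arylation may go in part to the carbon between the two benzyloxy groups, the phenol may be O-alkylated, or the product may be arylated a second time. The fallback sets out from 6 and 5 and comes back at 7. Compound 6 is acetylated (Ac2O, pyridine) to 3,5-bis(benzyloxy)phenyl acetate F1. With the hydroxyl masked as an ester, the carbon between the two benzyloxy groups has no para alkoxy activation and O-alkylation is excluded. Friedel–Crafts arylation of F1 (large excess, recoverable) by the cation from 5 (TMSOTf, CH2Cl2, −78 to −40 °C) should then go to the carbon ortho to the acetoxy group and para to a benzyloxy group, as in 1,3-dialkoxybenzenes, to give the O-acetate of 7 F2. Chemoselective cleavage of the phenolic acetate with hydrazine acetate in DMF, which spares the hindered gallate, returns to 7.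

Step 7. Etherification of the ortho-substituted phenol may be slow, so that elimination or ionization of the benzylic alcohol, with loss of configuration at the future C2, competes. The fallback sets out from 6 and 10 and comes back at 12. Mitsunobu coupling of the unhindered phenol 6 with 10 (PPh3, DIAD, THF) gives (R)-[(R)-oxiran-2-yl][3,4,5-tris(benzyloxy)phenyl]methyl 3,5-bis(benzyloxy)phenyl ether F3. The same AuCl3/AgOTf ring closure then forms C4–C4a on this monomeric ether and gives 2. Arylation of 2 (3 to 4 equiv) at C8 by the cation from 5 (TMSOTf, CH2Cl2, −78 °C), with the C8 over C6 preference known for benzylated flavan-3-ols, returns to the route at 12.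

Step 8. The epoxide may open at its internal carbon (5-exo closure), may rearrange by hydride shift to an aldehyde, or the acid may cleave the interflavan bond of the dimeric substrate. The fallback sets out from 2, 4 and 5 and comes back at 13. Compound 2 is esterified with 4 (DCC, DMAP, CH2Cl2) to octa-O-benzyl-(−)-epigallocatechin 3-O-gallate F4. F4 is arylated at C8 by the cation from 5 (TMSOTf, CH2Cl2, −78 °C) to give 13 directly. The lower unit is then taken from the natural flavan and no ring closure is needed.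

Further compounds
F1 | step 4 | 3,5-bis(benzyloxy)phenyl acetate | CC(=O)Oc1cc(OCc2ccccc2)cc(OCc2ccccc2)c1
F2 | step 4 | O-acetate of 7, (2R,3R)-4β-[2-acetoxy-4,6-bis(benzyloxy)phenyl]-5,7-bis(benzyloxy)-2-[3,4,5-tris(benzyloxy)phenyl]chroman-3-yl 3,4,5-tris(benzyloxy)benzoate | O=C(O[C@@H]1[C@@H](c2c(OCc3ccccc3)cc(OCc3ccccc3)cc2OC(C)=O)c2c(OCc3ccccc3)cc(OCc3ccccc3)cc2O[C@@H]1c1cc(OCc2ccccc2)c(OCc2ccccc2)c(OCc2ccccc2)c1)c1cc(OCc2ccccc2)c(OCc2ccccc2)c(OCc2ccccc2)c1
F3 | step 7 | (R)-[(R)-oxiran-2-yl][3,4,5-tris(benzyloxy)phenyl]methyl 3,5-bis(benzyloxy)phenyl ether | c1ccccc1COc1cc(OCc2ccccc2)cc(O[C@H](c2cc(OCc3ccccc3)c(OCc3ccccc3)c(OCc3ccccc3)c2)[C@H]2CO2)c1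
F4 | step 8 | octa-O-benzyl-(−)-epigallocatechin 3-O-gallate | O=C(O[C@@H]1Cc2c(OCc3ccccc3)cc(OCc3ccccc3)cc2O[C@@H]1c1cc(OCc2ccccc2)c(OCc2ccccc2)c(OCc2ccccc2)c1)c1cc(OCc2ccccc2)c(OCc2ccccc2)c(OCc2ccccc2)c1
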